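The runs stem from a simulated flask from invented constants, noise included.

- I started from what was left. At the last readings, starting material stood at 24.2%, 23.8% and 23.3% in Sunday's, Tuesday's and Thursday's runs, at loadings of 0.014 mol%, 0.028 mol% and 0.057 mol%. So I followed what remained to happen, not what had been made.

all flasks: starting material 0.20 M
- Sunday's: enzyme 0.014 mol%; run made earlier
- Tuesday's: enzyme 0.028 mol%; run made earlier
- Thursday's: enzyme 0.057 mol%; run made earlier
- larch: enzyme 0.05 mol%; time 4.0 h
- alder: enzyme 0.015 mol%; time 6.0 h

| run | time / h | target / % | starting material / % |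
|---|---|---|---|
| Sunday's | 0.250 | 21.4 | 60.8 |
| Sunday's | 0.667 | 38.4 | 32.4 |
| Sunday's | 1.33 | 43.5 | 24.3 |
| Sunday's | 2.00 | 44.5 | 22.7 |
| Sunday's | 3.00 | 42.8 | 24.2 |
| Tuesday's | 0.250 | 37.7 | 45.8 |
| Tuesday's | 0.667 | 49.7 | 28.9 |
| Tuesday's | 1.33 | 48.2 | 23.9 |
| Tuesday's | 2.00 | 46.4 | 24.8 |
| Tuesday's | 3.00 | 44.3 | 23.8 |
| Thursday's | 0.500 | 54.9 | 28.0 |
| Thursday's | 1.00 | 51.7 | 25.8 |
| Thursday's | 1.50 | 48.2 | 25.0 |
| Thursday's | 2.50 | 45.9 | 24.1 |
| Thursday's | 3.00 | 42.4 | 23.3 |

(each reading ± 1 percentage point)



* the winner by amount of target, in percent of the starting material charged; "neither" if no more than 2 percentage points parts them (larch / alder / neither)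
* how much target is there at the end, in percent of the starting material charged: larch
* how much target is there at the end, in percent of the starting material charged: alder

- The first instants belonged to the enzyme. In Thursday's run, target over starting material was already 1.96 at 0.500 h and still 1.82 at 3.00 h. Meanwhile the share missing from both went from 17.1% to twice that, at 34.3%.
- The middle was an overshoot, kinetic control giving way to thermodynamic control. I took the plateau of target as the mean of the last readings, 43.2%. Thursday's excess over it fell from 12 percentage points to 5 points in 1.00 h. Working with the fraction left, that reads as a rate of 0.846 h⁻¹, and so as an overshoot half-life, the time in which the excess of target over its plateau halves, of 0.819 h.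
- For the end, I laid larch on Thursday's curve, since their loadings are close. From Thursday's first reading to 4.0 h is 4.27 half-lives, which leaves 5.18% of the excess, so my larch stood at 43.8%. Alder, near Sunday's loading, starts from Sunday's peak reading and has 4.88 half-lives to run, giving 43.2%. The gap of 0.60 points is smaller than the margin of 2 points, so I called it neither.
- The forecast said neither, with 43.8% for larch and 43.5% for alder, a little above my alder; its ground was that the runs “converge on the same three-way equilibrium”.

    starting material + enzyme ⇌ complex (K = 11.0 M⁻¹, k = 220 M⁻¹ s⁻¹)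
    complex ⇌ enzyme + target (K = 0.170 M, k = 3.40 s⁻¹)
    starting material ⇌ dormant form (K = 1.50, k = 2.70 × 10⁻⁴ s⁻¹)
    2 complex → spent catalyst (k = 2.10 M⁻¹ s⁻¹)

- The flasks gave neither: larch 43.3%, alder 42.9%. Spent catalyst held 44.8% of the catalyst charged in larch at 4.00 h, yet that step made no difference to larch's target. Larch's own 45.8% at 2.00 h gives the half-life a further use: 2.44 half-lives later, 18.4% of its excess remains, which reckons to 43.7% at 4.0 h.
- Larch read at 1.0 h is 0.611 half-lives past Thursday's first reading, so the reckoning gives 50.9%. The flask gave 50.2%.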